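Two questions came before the meeting, both about what more enzyme does to the rate at one fixed conversion of a single flask, followed so far in Monday's run.

- Monday's: substrate 26 mM; enzyme 3.4 µM; the very flask that is asked about, followed so far
- flask: substrate 26 mM; enzyme 3.4 µM

Monday's run (percent of the substrate charged): time / min: product / % = 0.417: 8.2; 1.00: 18.8; 2.00: 35.8; 3.00: 51.0; 5.00: 74.8

(standard deviation of a reading: 0.3 percentage points)

- factor on the rate of making product when 50 % of the substrate are converted if enzyme is charged twice over
- factor on the rate when 50 % of the substrate are converted if enzyme is charged at 15 µM instead

- no earlier run changes the charge of enzyme; that part of a forecast is a guess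

The kineticist reported that the rate in Monday's run fell from 0.197 min⁻¹ of the charge in the first interval to 0.119 min⁻¹ in the last, and said that one curve cannot show whether the cause is the falling substrate or lost enzyme. The engineer proposed counting instead: by the conversion asked about, this flask must make 3820 turnovers per enzyme charged. This count, substrate converted per enzyme charged, she called the turnover load, a turnover number demanded of the charge.

Her rule was that if each turnover carries a fixed chance of losing the enzyme, the share lost is that chance times the load, and at a fixed charge of substrate and a fixed conversion more enzyme lowers the load. Charging the whole fall to this, and counting the turnovers between the midpoints of those intervals, the minutes read a chance of 8.78 × 10⁻⁵ per turnover, which puts the estimated loss in Monday's flask at 33.6 % at that conversion. The factor is then the charge ratio times the surviving share at the new load over the surviving share at the old one. This reckoning commits to 2.51 and 6.14.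

The forecast gave 2 (1.85 to 2.3) and 4.41 (3.8 to 5.3), holding that “at fixed conversion the rate should scale with enzyme”, and its first figure stands lower than this reckoning.

The flask gives 2.40 and 5.78.

    complex → spent catalyst (k = 0.120 min⁻¹)
    substrate + enzyme ⇌ complex (K = 1700 M⁻¹, k = 68000 M⁻¹ s⁻¹)
    complex → enzyme + product (k = 1600 min⁻¹)

The path from complex to spent catalyst holds the rate down: in the run without it, the rate in this flask at that conversion is 1.40 times the actual one. Each product made spends 7.50 × 10⁻⁵ of an enzyme, the constant of that path over the constant from complex to enzyme + product, so the load of 3820 costs this flask 28.7 % of its charge. In the flask at 15 µM the load is 867, which costs 6.50 %, and the factor from these shares is 5.78.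

The runs are simulated for substances that don't exist, noise included.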